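**Strategy.** Everything rests on cutting ring B (C1, C5–C10) at C6–C7 and C8–C9. The carbinol C6 and the methyl-bearing, later epoxidised C8–C9 bond flank the lone methylene C7, which is the imprint of a ketone carbon, an ynoate α-carbon and its β-carbon. Taking C7 and C8 (plus the C8 methyl) out as methyl but-2-ynoate leaves a cyclopentanone (C1, C5, C6, C9, C10) cis-fused to ring A (C1–C5); its pyrrolidine enamine (C6=C9), which already holds the C1 methyl and the protected C4 carbinol, is the precursor. In one operation, [2+2] cycloaddition and cyclobutene opening replace the C6–C9 bond by C6–C7 and C8–C9, giving ring B with all its functional carbons set.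

Key step: step 11

Assumption: commercial (S)-(+)-terpinen-4-ol is taken as enantiomerically pure; its carbinol centre (daucane C4) controls every later stereocentre.

Conventions: daucane numbering (C4 carries oxygen and isopropyl, C1 the angular methyl, C8 the ring B methyl); α is the face of the C1 methyl, β the opposite face; PMB = 4-methoxybenzyl.

Step 1
Reactants: 1 (S)-terpinen-4-ol; 2 4-methoxybenzyl chloride
Product: 3 (S)-4-isopropyl-4-(4-methoxybenzyloxy)-1-methylcyclohex-1-ene
Conditions: NaH, Bu4NI (cat.), DMF, 0 to 50 °C
Reagents that add atoms: 4-methoxybenzyl chloride, COc1ccc(CCl)cc1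
Why: Williamson etherification of the sodium alkoxide with a reactive benzylic halide masks the tertiary hydroxyl as an ether that withstands the bases, hydrides, light and heat used up to step 15 and is removed there under neutral oxidative conditions; no stereocentre is touched.

Step 2
Reactants: 3 PMB ether; 4 3-chloroperoxybenzoic acid
Product: 5 1,2-epoxide of 3 (either face; carbinol centre unchanged)
Conditions: mCPBA, NaHCO3, CH2Cl2, 0 °C
Reagents that add atoms: 3-chloroperoxybenzoic acid, OOC(=O)c1cccc(Cl)c1
Why: Prilezhaev epoxidation of the only alkene; the two epoxide diastereomers need not be separated because both epoxide carbons lose their stereochemistry in steps 3 and 4.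

Step 3
Reactants: 5 epoxide
Product: 8 4-isopropyl-4-(4-methoxybenzyloxy)-1-methylcyclohex-2-en-1-ol (both C1 epimers), via hydroxy selenide 6 (not isolated), via selenoxide 7 (not isolated)
Conditions: (PhSe)2, NaBH4, EtOH, 78 °C; then H2O2 (30% aq.), THF, 0 to 25 °C
Reagents that add atoms: none
Why: The selenolate opens the epoxide by SN2 attack at the less substituted carbon, and oxidation to the selenoxide triggers syn-elimination away from the hydrogen-free carbinol carbon, which shifts the double bond and leaves a tertiary allylic alcohol; both diastereomers converge in step 4.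

Step 4
Reactants: 8 tertiary allylic alcohol; 9 pyridinium chlorochromate
Product: 10 (R)-6-isopropyl-6-(4-methoxybenzyloxy)-3-methylcyclohex-2-en-1-one
Conditions: pyridinium chlorochromate (C5H5NH)[CrO3Cl], 4 Å molecular sieves, CH2Cl2, 25 °C
Reagents that add atoms: pyridinium chlorochromate, [O-][Cr](=O)(=O)Cl.c1cc[nH+]cc1
Why: Babler–Dauben oxidative transposition: the chromate ester of the tertiary allylic alcohol undergoes a [3,3] shift and the secondary allylic chromate is oxidised, so the carbonyl lands next to the ether-bearing carbon and the methyl-bearing carbon becomes the β-carbon of an enone; the carbinol stereocentre disappears.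

Step 5
Reactants: 10 enone; 11 vinylmagnesium bromide
Product: 13 (2R,5S)-2-isopropyl-2-(4-methoxybenzyloxy)-5-methyl-5-vinylcyclohexan-1-one (vinyl cis to isopropyl), via silyl enol ether 12 (not isolated)
Conditions: CH2=CHMgBr, CuBr·SMe2 (20 mol%), Me3SiCl, HMPA, THF, −78 °C; then 1 M HCl, THF, 0 °C
Reagents that add atoms: vinylmagnesium bromide, C=C[Mg]Br
Why: Copper-catalysed, chlorosilane-accelerated conjugate addition builds the quaternary centre (daucane C1); axial attack on the half-chair that keeps isopropyl pseudoequatorial and the ether oxygen pseudoaxial should place vinyl cis to isopropyl and trans to oxygen, and the enolate formed has no β-leaving group.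

Step 6
Reactants: 13 ketone; 14 4-acetamidobenzenesulfonyl azide
Product: 16 6-diazo-2-isopropyl-2-(4-methoxybenzyloxy)-5-methyl-5-vinylcyclohexan-1-one, via trifluoroacetyl ketone 15 (not isolated)
Conditions: LiN(SiMe3)2, THF, −78 °C; CF3CO2CH2CF3; then 4-acetamidobenzenesulfonyl azide, Et3N, H2O (1 equiv), MeCN, 25 °C
Reagents that add atoms: 4-acetamidobenzenesulfonyl azide, CC(=O)Nc1ccc(cc1)S(=O)(=O)N=[N+]=[N-]
Why: Detrifluoroacetylative (Regitz-type) diazo transfer: the ketone can enolise only towards the CH2 next to the quaternary carbon, this enolate is C-trifluoroacetylated, and the sulfonyl azide then delivers N2 with loss of the activating group; no stereocentre changes.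

Step 7
Reactants: 16 diazo ketone; 17 methanol
Product: 19 methyl 2-isopropyl-2-(4-methoxybenzyloxy)-5-methyl-5-vinylcyclopentane-1-carboxylate (ester/vinyl/isopropyl β; methyl and ether oxygen α), via ketene 18 (not isolated)
Conditions: hν (350 nm, Pyrex), CH3OH, 0 °C
Reagents that add atoms: methanol, CO
Why: Photochemical Wolff rearrangement of the cyclic α-diazo ketone contracts the ring to ring A (the oxygen-bearing carbon migrates with retention) and methanol traps the ketene; the ester enol should be protonated at C5 from the α face (C1 methyl and ether oxygen), away from isopropyl and vinyl, so the ester ends up cis to vinyl, and any C5 epimer drops out at step 9 because it cannot close a cis-fused ring.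

Step 8
Reactants: 19 methyl ester
Product: 20 2-isopropyl-2-(4-methoxybenzyloxy)-5-methyl-5-vinylcyclopentane-1-carbaldehyde (formyl/vinyl/isopropyl β)
Conditions: diisobutylaluminium hydride (1.1 equiv), CH2Cl2, −78 °C; aq. potassium sodium tartrate
Reagents that add atoms: none
Why: Partial hydride reduction of a hindered ester stops at the aluminium hemiacetal at −78 °C and releases the aldehyde only on work-up; C5, flanked by two fully substituted carbons, should not epimerise.

Step 9
Reactants: 20 aldehyde
Product: 21 cis-fused diquinanone (cyclopentanone C1/C5/C6/C9/C10 with C6=O fused to ring A; H5 and C1 methyl α; C4 O-PMB α; isopropyl β)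
Conditions: [Rh(norbornadiene)(Ph2PCH2CH2PPh2)]BF4 (10 mol%), H2 (activation), then Ar, CH2Cl2, 25 °C
Reagents that add atoms: none
Why: Cationic rhodium-catalysed intramolecular hydroacylation (aldehyde C–H oxidative addition, insertion of the vinyl group, reductive elimination) forms C6–C9 and closes the cyclopentanone; a bicyclo[3.3.0]octanone can only be cis-fused, so no new stereocentre arises.

Step 10
Reactants: 21 diquinanone; 22 pyrrolidine
Product: 23 pyrrolidine enamine of 21 (C6=C9; stereocentres as in 21)
Conditions: pyrrolidine (3 equiv), TsOH·H2O (2 mol%), toluene, reflux, Dean–Stark trap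
Reagents that add atoms: pyrrolidine, C1CCNC1
Why: Acid-catalysed condensation with azeotropic removal of water gives the enamine, whose double bond goes to the CH2 carbon C9 because the alternative through the tertiary C5, next to the fully substituted C4, would suffer severe allylic strain.

Step 11
Reactants: 23 enamine; 24 methyl but-2-ynoate
Product: 26 ring B aminodiene ester (cis-fused bicyclo[5.3.0]deca-diene: pyrrolidine on C6; CO2CH3 on C7; methyl on C8; C6=C7 and C8=C9; C1/C4/C5 as in 21), via aminocyclobutene 25 (not isolated)
Conditions: methyl but-2-ynoate (3 equiv), toluene, 110 °C, sealed tube, Ar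
Reagents that add atoms: methyl but-2-ynoate, CC#CC(=O)OC
Why: The nucleophilic enamine carbon C9 adds to the methyl-bearing β-carbon of the ynoate (C8), the iminium/allenolate zwitterion collapses by C7–C6 bond formation on the same convex face, and the donor–acceptor aminocyclobutene 25 then opens across the old C6–C9 bond to the push–pull aminodiene. The closest known reaction is the [2+2] cycloaddition and ring opening of cyclic ketone enamines with propiolates and acetylenedicarboxylates, a two-carbon ring expansion; the β-methyl ynoate is a weaker acceptor, hence the excess, the aprotic non-polar solvent and the heat. Ring B is thus closed by expansion of the cyclopentanone (stepwise polar four-ring formation, then 4π electrocyclic opening), not by end-to-end cyclisation. No stereocentre is created: C6 and C9 become sp2, the two cyclobutene centres are transient, and C1, C4 and C5 are spectators. Two regiochemical choices are needed: the enamine must lie towards C9, which the hindered ring-fusion carbon C5 secures in step 10, and C9 must bond to the ynoate carbon carrying methyl, which the polarity of the conjugated ester secures. Ring closure rather than proton transfer to an open-chain Michael adduct is favoured by the aprotic medium.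

Step 12
Reactants: 26 aminodiene ester; 27 water
Product: 28 β-keto ester (C6 ketone; C7 CO2CH3; C8=C9; cis-fused; keto/enol/alkylidene tautomers)
Conditions: AcOH–H2O–THF (2:1:1), 45 °C
Reagents that add atoms: water, O
Why: Hydrolysis of the vinylogous carbamate (C-protonation, then hydrolysis of the iminium ion) frees the C6 carbonyl; all tautomers of the β-keto ester give the same ketone in step 13, and C5 is not enolised under these mildly acidic conditions.

Step 13
Reactants: 28 β-keto ester
Product: 29 cis-fused β,γ-enone (C6 ketone; C8=C9; H5 α; C4 O-PMB)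
Conditions: LiCl, H2O, DMSO, 140 °C
Reagents that add atoms: none
Why: Krapcho dealkoxycarbonylation (chloride attacks the ester methyl, CO2 is lost) leaves a dienolate that water protonates kinetically at C7, so the β,γ-enone should predominate; accompanying alkene or C5 isomers are tolerated because all converge in step 14.

Step 14
Reactants: 29 cis-fused β,γ-enone
Product: 32 trans-fused β,γ-enone (C6 ketone; C8=C9; H5 β; C4 O-PMB α), via conjugated trans enone 30 (not isolated), via potassium dienolate 31 (not isolated)
Conditions: NaOCH3 (0.3 equiv), CH3OH, 40 °C; evaporate; then KOC(CH3)3 (4 equiv), t-BuOH–THF, Ar, 0 °C; inverse quench into AcOH–H2O, 0 °C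
Reagents that add atoms: none
Why: Reversible enolisation by catalytic methoxide equilibrates C7 and C5 and should funnel the material into the conjugated, trans-fused enone 30 (hydroazulenones with the carbonyl next to the ring fusion are generally more stable trans, and epimerisation moves C6 off the face of the isopropyl group); deconjugation by kinetic C7 protonation of the extended dienolate 31 then restores C8=C9, so C5 (H5 β) is set under thermodynamic control.

Step 15
Reactants: 32 trans-fused β,γ-enone
Product: 33 4-hydroxy ketone (trans-fused; free tertiary C4 OH α; C6 ketone; C8=C9)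
Conditions: DDQ, CH2Cl2–pH 7 phosphate buffer (10:1), 0 to 25 °C
Reagents that add atoms: none
Why: Oxidative cleavage of the 4-methoxybenzyl ether (hydride abstraction, hydrolysis of the oxocarbenium ion) proceeds under buffered neutral conditions, so the β-hydroxy ketone is never enolised and retro-aldol opening, alkene migration and C5 epimerisation should be avoided.

Step 16
Reactants: 33 4-hydroxy ketone; 34 4-(tert-butyldimethylsilyloxy)-3-methoxybenzaldehyde
Product: 35 C4 4-(tert-butyldimethylsilyloxy)-3-methoxybenzoate with free 6β-hydroxyl (trans-fused; C8=C9)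
Conditions: SmI2 (0.3 equiv), 34 (5 equiv), THF, −10 °C
Reagents that add atoms: 4-(tert-butyldimethylsilyloxy)-3-methoxybenzaldehyde, COc1cc(C=O)ccc1O[Si](C)(C)C(C)(C)C
Why: Evans–Tishchenko reduction: the samarium-bound hemiacetal of the C4 hydroxyl and the aldehyde passes its hydride intramolecularly to C6 through a six-membered chair-like transition state, so the acyl group ends on the tertiary C4 oxygen and the new hydroxyl is 1,3-anti to it (hydride on the α face, 6-OH β), which settles the tertiary ester and the C6 configuration together.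

Step 17
Reactants: 35 homoallylic alcohol; 36 tert-butyl hydroperoxide
Product: 37 8β,9β-epoxide of 35 (phenol still silylated)
Conditions: VO(acac)2 (5 mol%), t-BuOOH (decane), CH2Cl2, 0 to 25 °C
Reagents that add atoms: tert-butyl hydroperoxide, CC(C)(C)OO
Why: Hydroxyl-directed epoxidation: the vanadium alkoxide of the homoallylic 6β-hydroxyl delivers the peroxide oxygen to C8=C9 on its own face, setting C8 and C9 syn to the hydroxyl, while the ester and the silylated phenol are inert.

Step 18
Reactants: 37 silylated epoxide
Product: 38 target CNP0315707.1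
Conditions: Bu4NF, AcOH (1:1), THF, 0 °C
Reagents that add atoms: none
Why: Fluoride-mediated cleavage of the phenolic silyl ether is fast, and the acetic acid buffer keeps the C6 hydroxyl protonated so that neither acyl migration from O4 to O6 nor epoxide opening should occur; no stereocentre is affected.

**Compound list**

1 | (S)-terpinen-4-ol | CC1=CC[C@](O)(C(C)C)CC1 | starting material
2 | 4-methoxybenzyl chloride | COc1ccc(CCl)cc1 | starting material
3 | (S)-4-isopropyl-4-(4-methoxybenzyloxy)-1-methylcyclohex-1-ene | CC1=CC[C@](OCc2ccc(OC)cc2)(C(C)C)CC1 | intermediate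
4 | 3-chloroperoxybenzoic acid | OOC(=O)c1cccc(Cl)c1 | starting material
5 | 1,2-epoxide of 3 (both faces) | CC12OC1C[C@](OCc3ccc(OC)cc3)(C(C)C)CC2 | intermediate
6 | 4-isopropyl-4-(4-methoxybenzyloxy)-1-methyl-2-(phenylselanyl)cyclohexan-1-ol (diastereomers) | CC1(O)C([Se]c2ccccc2)C[C@](OCc2ccc(OC)cc2)(C(C)C)CC1 | intermediate
7 | selenoxide of 6 | CC1(O)C([Se](=O)c2ccccc2)C[C@](OCc2ccc(OC)cc2)(C(C)C)CC1 | intermediate
8 | 4-isopropyl-4-(4-methoxybenzyloxy)-1-methylcyclohex-2-en-1-ol (both C1 epimers) | CC1(O)C=C[C@](OCc2ccc(OC)cc2)(C(C)C)CC1 | intermediate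
9 | pyridinium chlorochromate | [O-][Cr](=O)(=O)Cl.c1cc[nH+]cc1 | starting material
10 | (R)-6-isopropyl-6-(4-methoxybenzyloxy)-3-methylcyclohex-2-en-1-one | CC1=CC(=O)[C@](OCc2ccc(OC)cc2)(C(C)C)CC1 | intermediate
11 | vinylmagnesium bromide | C=C[Mg]Br | starting material
12 | trimethylsilyl enol ether of 13 | C=C[C@]1(C)C=C(O[Si](C)(C)C)[C@](OCc2ccc(OC)cc2)(C(C)C)CC1 | intermediate
13 | (2R,5S)-2-isopropyl-2-(4-methoxybenzyloxy)-5-methyl-5-vinylcyclohexan-1-one | C=C[C@]1(C)CC(=O)[C@](OCc2ccc(OC)cc2)(C(C)C)CC1 | intermediate
14 | 4-acetamidobenzenesulfonyl azide | CC(=O)Nc1ccc(cc1)S(=O)(=O)N=[N+]=[N-] | starting material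
15 | 6-trifluoroacetyl derivative of 13 | C=C[C@]1(C)C(C(=O)C(F)(F)F)C(=O)[C@](OCc2ccc(OC)cc2)(C(C)C)CC1 | intermediate
16 | 6-diazo derivative of 13 | C=C[C@]1(C)C(=[N+]=[N-])C(=O)[C@](OCc2ccc(OC)cc2)(C(C)C)CC1 | intermediate
17 | methanol | CO | starting material
18 | ring-contracted ketene (C5=C6=O on ring A) | COc1ccc(CO[C@@]2(C(C)C)CC[C@](C)(C=C)C2=C=O)cc1 | intermediate
19 | methyl 2-isopropyl-2-(4-methoxybenzyloxy)-5-methyl-5-vinylcyclopentane-1-carboxylate (ester, vinyl, isopropyl β) | COc1ccc(CO[C@@]2(C(C)C)CC[C@](C)(C=C)[C@@H]2C(=O)OC)cc1 | intermediate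
20 | corresponding cyclopentane-1-carbaldehyde (formyl, vinyl, isopropyl β) | COc1ccc(CO[C@@]2(C(C)C)CC[C@](C)(C=C)[C@@H]2C=O)cc1 | intermediate
21 | cis-fused diquinanone (C6 ketone; H5 and C1 methyl α; 4-O-PMB α; isopropyl β) | COc1ccc(CO[C@@]2(C(C)C)CC[C@]3(C)CCC(=O)[C@@H]32)cc1 | intermediate
22 | pyrrolidine | C1CCNC1 | starting material
23 | pyrrolidine enamine of 21 (C6=C9) | COc1ccc(CO[C@@]2(C(C)C)CC[C@]3(C)CC=C(N4CCCC4)[C@@H]32)cc1 | intermediate
24 | methyl but-2-ynoate | CC#CC(=O)OC | starting material
25 | aminocyclobutene (C6–C7=C8–C9 ring on the convex face) | COc1ccc(CO[C@@]2(C(C)C)CC[C@]3(C)C[C@H]4C(C)=C(C(=O)OC)[C@@]4(N5CCCC5)[C@@H]32)cc1 | intermediate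
26 | ring B aminodiene ester (cis-fused) | COc1ccc(CO[C@@]2(C(C)C)CC[C@]3(C)CC=C(C)C(C(=O)OC)=C(N4CCCC4)[C@@H]32)cc1 | intermediate
27 | water | O | starting material
28 | cis-fused β-keto ester (keto form shown) | COc1ccc(CO[C@@]2(C(C)C)CC[C@]3(C)CC=C(C)C(C(=O)OC)C(=O)[C@@H]32)cc1 | intermediate
29 | cis-fused β,γ-enone | COc1ccc(CO[C@@]2(C(C)C)CC[C@]3(C)CC=C(C)CC(=O)[C@@H]32)cc1 | intermediate
30 | trans-fused conjugated enone (C7=C8) | COc1ccc(CO[C@@]2(C(C)C)CC[C@]3(C)CCC(C)=CC(=O)[C@H]32)cc1 | intermediate
31 | potassium dienolate of 30 | COc1ccc(CO[C@@]2(C(C)C)CC[C@]3(C)CC=C(C)C=C([O-])[C@H]32)cc1.[K+] | intermediate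
32 | trans-fused β,γ-enone | COc1ccc(CO[C@@]2(C(C)C)CC[C@]3(C)CC=C(C)CC(=O)[C@H]32)cc1 | intermediate
33 | trans-fused 4-hydroxy ketone (C8=C9) | O[C@@]1(C(C)C)CC[C@]2(C)CC=C(C)CC(=O)[C@H]21 | intermediate
34 | 4-(tert-butyldimethylsilyloxy)-3-methoxybenzaldehyde | COc1cc(C=O)ccc1O[Si](C)(C)C(C)(C)C | starting material
35 | C4 silylated vanillate with free 6β-hydroxyl | COc1cc(C(=O)O[C@@]2(C(C)C)CC[C@]3(C)CC=C(C)C[C@H](O)[C@H]32)ccc1O[Si](C)(C)C(C)(C)C | intermediate
36 | tert-butyl hydroperoxide | CC(C)(C)OO | starting material
37 | 8β,9β-epoxide of 35 | COc1cc(C(=O)O[C@@]2(C(C)C)CC[C@]3(C)C[C@@H]4O[C@]4(C)C[C@H](O)[C@H]32)ccc1O[Si](C)(C)C(C)(C)C | intermediate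
38 | CNP0315707.1 | COc1cc(C(=O)O[C@@]2(C(C)C)CC[C@]3(C)C[C@@H]4O[C@]4(C)C[C@H](O)[C@H]32)ccc1O | target

**Step count.** Total: 18 steps. Longest linear sequence: 18 steps (from 1; all other components are commercial).

**Steps most likely to fail**

Step 11. The cycloaddition may stall because the β-methyl ynoate is a weak acceptor, while prolonged heating diverts the enamine into open-chain proton-transfer adducts. The fallback sets out from 23 and returns at 30. The ring expansion is run with the far more reactive methyl propiolate and the C8 methyl is added afterwards.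
- 23 and methyl propiolate (Et2O, 0 to 35 °C) give the C8-unsubstituted aminodiene ester F1.
- Aqueous acetic acid gives the β-keto ester F2.
- LiCl in wet DMSO, then NaOCH3 in methanol, gives the trans-fused conjugated enone F3.
- Me2CuLi with Me3SiCl adds methyl to C8 and gives the silyl enol ether F4.
- Saegusa–Ito oxidation with Pd(OAc)2 in acetonitrile restores C7=C8 and gives 30, which re-enters step 14 at the dienolate stage.

Step 14. The equilibrium at C5 may not favour the trans fusion sufficiently, the C5 enolate may expel the C4 ether oxygen by β-elimination, or quenching may protonate the dienolate at C9 and return the conjugated enone. The fallback sets out from 29 and returns at 32. Equilibration is moved from enolates to enamines: condensation of 29 with pyrrolidine (TsOH cat., toluene, reflux, water removal) gives the linear dienamine F5, in which C5 equilibrates through iminium/enamine tautomers without an oxyanion. Buffered hydrolysis (AcOH, NaOAc, H2O–THF, 0 °C) protonates it kinetically at C7 and releases 32.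

Step 16. The samarium alkoxide may open ring A by retro-aldol cleavage, or the hindered tertiary carbinol may fail to form the hemiacetal, so that no hydride is transferred. The fallback sets out from 33 and returns at 35. Reduction and esterification are separated.
- Me4NBH(OAc)3 in MeCN–AcOH at −20 °C (Evans–Saksena reduction) gives the 1,3-anti diol F6.
- 4-Methoxybenzyl trichloroacetimidate with catalytic La(O3SCF3)3 protects only the secondary C6 hydroxyl and gives the mono-ether F7.
- The lithium alkoxide of the tertiary alcohol (LiN(SiMe3)2, THF, −78 °C) is acylated with 4-(tert-butyldimethylsilyloxy)-3-methoxybenzoyl chloride F8 (made from the acid with oxalyl chloride) to give the ester F9.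
- DDQ in buffered CH2Cl2 removes the 4-methoxybenzyl group and gives 35.

**Further compounds**

F1 | step 11 | aminodiene ester lacking the C8 methyl (cis-fused) | COc1ccc(CO[C@@]2(C(C)C)CC[C@]3(C)CC=CC(C(=O)OC)=C(N4CCCC4)[C@@H]32)cc1
F2 | step 11 | β-keto ester lacking the C8 methyl (cis-fused, keto form) | COc1ccc(CO[C@@]2(C(C)C)CC[C@]3(C)CC=CC(C(=O)OC)C(=O)[C@@H]32)cc1
F3 | step 11 | trans-fused conjugated enone lacking the C8 methyl (C7=C8) | COc1ccc(CO[C@@]2(C(C)C)CC[C@]3(C)CCC=CC(=O)[C@H]32)cc1
F4 | step 11 | trimethylsilyl enol ether (C6=C7) with C8 methyl (C8 epimers) | COc1ccc(CO[C@@]2(C(C)C)CC[C@]3(C)CCC(C)C=C(O[Si](C)(C)C)[C@H]32)cc1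
F5 | step 14 | linear pyrrolidine dienamine (N on C6; C6=C7 and C8=C9; trans-fused) | COc1ccc(CO[C@@]2(C(C)C)CC[C@]3(C)CC=C(C)C=C(N4CCCC4)[C@H]32)cc1
F6 | step 16 | 1,3-anti diol (4α-OH, 6β-OH; C8=C9) | O[C@@]1(C(C)C)CC[C@]2(C)CC=C(C)C[C@H](O)[C@H]21
F7 | step 16 | 6-O-(4-methoxybenzyl) ether of F6 | O[C@@]1(C(C)C)CC[C@]2(C)CC=C(C)C[C@H](OCc3ccc(OC)cc3)[C@H]21
F8 | step 16 | 4-(tert-butyldimethylsilyloxy)-3-methoxybenzoyl chloride | COc1cc(C(Cl)=O)ccc1O[Si](C)(C)C(C)(C)C
F9 | step 16 | C4 silylated vanillate of F7 | COc1cc(C(=O)O[C@@]2(C(C)C)CC[C@]3(C)CC=C(C)C[C@H](OCc4ccc(OC)cc4)[C@H]32)ccc1O[Si](C)(C)C(C)(C)C
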